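**Retrosynthetic overview**

1. The aryl allyl ether is cut last (Mitsunobu) into 4-hydroxy-5-methylcoumarin 22, whose pyranone ring is closed on a preformed benzene ring, and allylic alcohol 19. The E-trisubstituted allylic alcohol comes from a terminal alkyne by carboalumination and formaldehyde capture.
2. The 7-oxabicyclo[2.2.1]heptane (C1 = C(Me)–O, C2 = CH–chain, C3 = CMe2, C4 = CH–O, C5/C6 = CH2CH2, O7) is opened at C5–C6 and O7–C1 together. This gives the acyclic epoxy-ene 14; in the forward step the cyclohexane C1–C6 closes first and the oxolane bridge second, in the same operation.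
3. The enabling feature is the oxolane ring O7–C1–C6–C5–C4. O7 sits on C4 next to the C5 methylene, which is the retron of a monosubstituted oxirane. C1 is a methyl-bearing, fully substituted carbon next to the C6 methylene, which is the retron of an isopropenyl group that gives a tertiary cation. The C3 gem-dimethyl group between C2 and C4 makes the inner oxirane carbon neopentylic.
4. Epoxy-ene 14 comes from (S)-carvone. Carvone C5 with its isopropenyl group becomes C2, α′-dimethylation gives C3, and cleavage of the carvone C1–C2 bond gives a methyl ketone (to the alkyne) and an acid (to the chloromethyl ketone, then reagent-controlled reduction and oxirane closure).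

Key step: step 8

Assumption: (S)-(+)-carvone and 1-(2-hydroxy-6-methylphenyl)ethanone are taken as catalogue compounds; the coumarin is made from the latter in one step.

**Route**

Step 1
Reactants: 1 (S)-(+)-carvone
Product: 3 (5R)-2,6,6-trimethyl-5-(prop-1-en-2-yl)cyclohex-2-en-1-one (6,6-dimethylcarvone), via 6-methylcarvone 2 (not isolated)
Conditions: LiN(i-Pr)2 (1.1 equiv), THF, −78 °C, MeI; then LiN(i-Pr)2 (1.2 equiv), DMPU, −78 °C, MeI, → 0 °C
Reagents that add atoms: iodomethane, CI
Why: Kinetic deprotonation of the enone can occur only at C6 (cross-conjugated α′-enolate, C2 is sp2), so two successive enolate alkylations (SN2 on MeI) install the gem-dimethyl group, and the non-enolisable C5 stereocentre is carried unchanged from carvone.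

Step 2
Reactants: 3 6,6-dimethylcarvone
Product: 5 trimethyl{[(5R)-2,6,6-trimethyl-5-(prop-1-en-2-yl)cyclohex-1-en-1-yl]oxy}silane, via lithium enolate 4 (not isolated)
Conditions: LiBH(s-Bu)3 (L-Selectride, 1.1 equiv), THF, −78 °C; then TMSCl/Et3N, −78 → 0 °C; bulb-to-bulb distillation
Reagents that add atoms: chlorotrimethylsilane, C[Si](C)(C)Cl
Why: LiBH(s-Bu)3 should deliver hydride 1,4 to the β-unsubstituted cyclohexenone (conjugate reduction), and O-silylation of the regiospecific enolate fixes the enol double bond toward C2, the only side that can enolise, with no new stereocentre.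

Step 3
Reactants: 5 silyl enol ether
Product: 7 (3R)-2,2-dimethyl-6-oxo-3-(prop-1-en-2-yl)heptanoic acid, via trimethylsilyl ester 6 (not isolated)
Conditions: O3 (1.0 equiv, titrated solution in CH2Cl2), CH2Cl2, −78 °C; Me2S, → rt; aqueous work-up at pH 3
Reagents that add atoms: ozone, [O-][O+]=O
Why: Ozonolysis of a silyl enol ether: the tetrasubstituted, oxygen-activated double bond should react with ozone much faster than the 1,1-disubstituted isopropenyl group, so one equivalent cleaves only the ring and gives the methyl ketone and, through the silyl ester, the acid.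

Step 4
Reactants: 7 keto acid
Product: 8 methyl (3R)-2,2-dimethyl-6-oxo-3-(prop-1-en-2-yl)heptanoate
Conditions: MeI, K2CO3, DMF, rt
Reagents that add atoms: iodomethane, CI
Why: Carboxylate O-alkylation (SN2 on MeI) is insensitive to the α-quaternary centre and leaves the ketone untouched under K2CO3.

Step 5
Reactants: 8 keto ester
Product: 10 methyl (3R)-2,2-dimethyl-3-(prop-1-en-2-yl)hept-6-ynoate, via enol phosphate 9 (not isolated)
Conditions: LiN(i-Pr)2 (1.1 equiv), THF, −78 °C; ClP(O)(OEt)2, −78 °C → rt; LiN(i-Pr)2 (2.3 equiv), −78 °C → rt; aq. NH4Cl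
Reagents that add atoms: none
Why: Negishi's one-pot conversion of a methyl ketone into a terminal alkyne (kinetic enolisation on the CH3 side, O-phosphorylation, base-induced elimination of diethyl phosphate) should work here because the ester has no α-hydrogen and is too hindered for amide attack.

Step 6
Reactants: 10 alkynyl ester
Product: 12 (4R)-1-chloro-3,3-dimethyl-4-(prop-1-en-2-yl)oct-7-yn-2-one, via tetrahedral lithium alkoxide 11 (not isolated)
Conditions: ICH2Cl (3 equiv), MeLi·LiBr (3 equiv, slow addition), THF, −78 °C; sat. aq. NH4Cl at −78 °C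
Reagents that add atoms: chloroiodomethane, ClCI
Why: Chloromethyllithium, formed in situ by I/Li exchange, adds to the ester to give a tetrahedral alkoxide that is stable at −78 °C and releases the α-chloroketone only on quench (carbenoid homologation of esters to chloromethyl ketones); the excess covers transient deprotonation of the alkyne, which is reprotonated at quench.

Step 7
Reactants: 12 chloromethyl ketone
Product: 14 (2R)-2-[(3R)-2-methyl-3-(prop-1-en-2-yl)hept-6-yn-2-yl]oxirane, via chlorohydrin 13 (not isolated)
Conditions: (R)-2-methyl-CBS-oxazaborolidine (20 mol %), catecholborane (1.5 equiv), toluene, −78 → −40 °C; then MeOH, 2 M aq. NaOH, 0 °C → rt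
Reagents that add atoms: none
Why: Oxazaborolidine-catalysed (CBS) reduction with catecholborane, which does not hydroborate the alkene or alkyne at low temperature, should give the (R) carbinol because the (R) catalyst reads the tert-alkyl group as large and CH2Cl as small, and the chlorohydrin then closes to the oxirane by intramolecular Williamson displacement at CH2 without touching the carbinol centre.

Step 8
Reactants: 14 epoxy-ene
Product: 16 (1R,2S,4S)-2-(but-3-yn-1-yl)-1,3,3-trimethyl-7-oxabicyclo[2.2.1]heptane, via cyclohexyl cation 15 (not isolated)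
Conditions: BF3·OEt2 (0.5 equiv), CH2Cl2 (0.01 M), −78 → −40 °C; Et3N, then aq. NaHCO3
Reagents that add atoms: none
Why: Proposed new method: BF3 coordination makes the oxirane CH2 a primary electrophile that the isopropenyl CH2 attacks intramolecularly in an SN2-like, anti fashion (Markovnikov at the alkene), which closes the carbocycle and leaves tertiary cation 15, and the BF3-bound alkoxide on C4 then captures this cation across the ring to give the ether bridge and release BF3. The closest known reaction type is the Lewis acid epoxy-olefin cyclisation of epoxy-polyprenoids that ends in a 7-oxabicyclo[2.2.1]heptane, here with the oxirane turned round so that its unsubstituted terminus is the electrophile, and BF3-activated terminal oxiranes are known to be opened at CH2 by carbon nucleophiles. The cyclohexane closes 6-endo with respect to both the alkene and the oxirane (both oxirane carbons end in the ring) through a chair with the butynyl chain and the departing oxygen equatorial, and the oxolane closes by transannular 1,4 C–O capture of the cation through a boat. The only new stereocentre, C1, has no freedom, because the oxygen can bridge only from the face on which it sits at C4, so the (R) oxirane centre sets (1R), and its cis relation to the carvone-derived C2 substituent places the chain exo. The step needs opening at the oxirane CH2 and not at the inner carbon (which would give a cyclopentane or a Wagner–Meerwein or Meinwald shift); the inner carbon is neopentylic, which blocks backside attack and disfavours ionisation, the gem-dimethyl group folds the chain (Thorpe–Ingold effect), and low temperature keeps the alkyne and the isopropenyl group from reacting otherwise.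

Step 9
Reactants: 16 bicyclic alkyne
Product: 19 (2E)-3-methyl-5-[(1R,2S,4S)-1,3,3-trimethyl-7-oxabicyclo[2.2.1]heptan-2-yl]pent-2-en-1-ol, via alkenyldimethylalane 17 (not isolated), via lithium alkenylalanate 18 (not isolated)
Conditions: Me3Al (2.5 equiv), Cp2ZrCl2 (0.25 equiv), CH2Cl2, 0 °C → rt; volatiles removed; n-BuLi, THF/hexane, −78 °C; (CH2O)n, → rt; cold 1 M HCl
Reagents that add atoms: trimethylaluminium, C[Al](C)C; formaldehyde (from paraformaldehyde), C=O
Why: Negishi zirconium-catalysed carboalumination adds Me–Al syn across the terminal alkyne with methyl on the inner carbon, and the alkenylalanate adds to formaldehyde with retention, which should fix the E geometry of the allylic alcohol while the isolated ether is inert.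

Step 10
Reactants: 20 1-(2-hydroxy-6-methylphenyl)ethanone
Product: 22 4-hydroxy-5-methyl-2H-chromen-2-one, via β-keto ester 21 (not isolated)
Conditions: NaH (3 equiv), diethyl carbonate (3 equiv), toluene, 110 °C; then 2 M HCl
Reagents that add atoms: diethyl carbonate, CCOC(=O)OCC
Why: Claisen-type C-acylation of the ketone enolate by diethyl carbonate followed by lactonisation of the phenoxide onto the β-keto ester is the classical 4-hydroxycoumarin synthesis from a 2-hydroxyacetophenone.

Step 11
Reactants: 19 allylic alcohol; 22 4-hydroxy-5-methyl-2H-chromen-2-one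
Product: 23 5-methyl-4-{[(2E)-3-methyl-5-[(1R,2S,4S)-1,3,3-trimethyl-7-oxabicyclo[2.2.1]heptan-2-yl]pent-2-en-1-yl]oxy}-2H-chromen-2-one
Conditions: PPh3, DIAD, THF, 0 °C → rt
Reagents that add atoms: none
Why: Mitsunobu etherification: the acidic 4-hydroxycoumarin is the pronucleophile and should displace the primary allylic oxyphosphonium by SN2 at CH2, so the E double bond and all stereocentres are untouched.

**Compound list**

1 | (S)-(+)-carvone, (5S)-2-methyl-5-(prop-1-en-2-yl)cyclohex-2-en-1-one | O=C1C(C)=CC[C@H](C(C)=C)C1 | starting material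
2 | (5S,6RS)-2,6-dimethyl-5-(prop-1-en-2-yl)cyclohex-2-en-1-one (6-methylcarvone, C6 epimers) | O=C1C(C)=CC[C@H](C(C)=C)C1C | intermediate
3 | (5R)-2,6,6-trimethyl-5-(prop-1-en-2-yl)cyclohex-2-en-1-one | O=C1C(C)=CC[C@H](C(C)=C)C1(C)C | intermediate
4 | lithium (5R)-2,6,6-trimethyl-5-(prop-1-en-2-yl)cyclohex-1-en-1-olate | [Li+].[O-]C1=C(C)CC[C@H](C(C)=C)C1(C)C | intermediate
5 | trimethyl{[(5R)-2,6,6-trimethyl-5-(prop-1-en-2-yl)cyclohex-1-en-1-yl]oxy}silane | C[Si](C)(C)OC1=C(C)CC[C@H](C(C)=C)C1(C)C | intermediate
6 | trimethylsilyl (3R)-2,2-dimethyl-6-oxo-3-(prop-1-en-2-yl)heptanoate | CC(=O)CC[C@H](C(C)=C)C(C)(C)C(=O)O[Si](C)(C)C | intermediate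
7 | (3R)-2,2-dimethyl-6-oxo-3-(prop-1-en-2-yl)heptanoic acid | CC(=O)CC[C@H](C(C)=C)C(C)(C)C(=O)O | intermediate
8 | methyl (3R)-2,2-dimethyl-6-oxo-3-(prop-1-en-2-yl)heptanoate | CC(=O)CC[C@H](C(C)=C)C(C)(C)C(=O)OC | intermediate
9 | diethyl (5R)-7-methoxy-6,6-dimethyl-7-oxo-5-(prop-1-en-2-yl)hept-1-en-2-yl phosphate | C=C(OP(=O)(OCC)OCC)CC[C@H](C(C)=C)C(C)(C)C(=O)OC | intermediate
10 | methyl (3R)-2,2-dimethyl-3-(prop-1-en-2-yl)hept-6-ynoate | C#CCC[C@H](C(C)=C)C(C)(C)C(=O)OC | intermediate
11 | lithium (4R)-1-chloro-2-methoxy-3,3-dimethyl-4-(prop-1-en-2-yl)oct-7-yn-2-olate (tetrahedral adduct, alkyne drawn protonated, new centre undefined) | C#CCC[C@H](C(C)=C)C(C)(C)C([O-])(OC)CCl.[Li+] | intermediate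
12 | (4R)-1-chloro-3,3-dimethyl-4-(prop-1-en-2-yl)oct-7-yn-2-one | C#CCC[C@H](C(C)=C)C(C)(C)C(=O)CCl | intermediate
13 | (2R,4R)-1-chloro-3,3-dimethyl-4-(prop-1-en-2-yl)oct-7-yn-2-ol | C#CCC[C@H](C(C)=C)C(C)(C)[C@@H](O)CCl | intermediate
14 | (2R)-2-[(3R)-2-methyl-3-(prop-1-en-2-yl)hept-6-yn-2-yl]oxirane | C#CCC[C@H](C(C)=C)C(C)(C)[C@@H]1CO1 | intermediate
15 | (2R,4S)-2-(but-3-yn-1-yl)-1,3,3-trimethyl-4-(trifluoroboranuidyloxy)cyclohexan-1-ylium (zwitterion) | C#CCC[C@H]1C(C)(C)[C@@H](O[B-](F)(F)F)CC[C+]1C | intermediate
16 | (1R,2S,4S)-2-(but-3-yn-1-yl)-1,3,3-trimethyl-7-oxabicyclo[2.2.1]heptane | C#CCC[C@H]1C(C)(C)[C@@H]2CC[C@@]1(C)O2 | intermediate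
17 | dimethyl{(1E)-2-methyl-4-[(1R,2S,4S)-1,3,3-trimethyl-7-oxabicyclo[2.2.1]heptan-2-yl]but-1-en-1-yl}alumane | C/C(=C\[Al](C)C)CC[C@H]1C(C)(C)[C@@H]2CC[C@@]1(C)O2 | intermediate
18 | lithium butyl(dimethyl){(1E)-2-methyl-4-[(1R,2S,4S)-1,3,3-trimethyl-7-oxabicyclo[2.2.1]heptan-2-yl]but-1-en-1-yl}aluminate | [Li+].C/C(=C\[Al-](C)(C)CCCC)CC[C@H]1C(C)(C)[C@@H]2CC[C@@]1(C)O2 | intermediate
19 | (2E)-3-methyl-5-[(1R,2S,4S)-1,3,3-trimethyl-7-oxabicyclo[2.2.1]heptan-2-yl]pent-2-en-1-ol | C/C(=C\CO)CC[C@H]1C(C)(C)[C@@H]2CC[C@@]1(C)O2 | intermediate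
20 | 1-(2-hydroxy-6-methylphenyl)ethanone | CC(=O)c1c(C)cccc1O | starting material
21 | ethyl 3-(2-hydroxy-6-methylphenyl)-3-oxopropanoate (present as its sodium salt) | CCOC(=O)CC(=O)c1c(C)cccc1O | intermediate
22 | 4-hydroxy-5-methyl-2H-chromen-2-one | Cc1cccc2oc(=O)cc(O)c12 | intermediate
23 | 5-methyl-4-{[(2E)-3-methyl-5-[(1R,2S,4S)-1,3,3-trimethyl-7-oxabicyclo[2.2.1]heptan-2-yl]pent-2-en-1-yl]oxy}-2H-chromen-2-one | C/C(=C\COc1cc(=O)oc2cccc(C)c12)CC[C@H]1C(C)(C)[C@@H]2CC[C@@]1(C)O2 | target

**Step count**

Total steps: 11. Longest linear sequence: 10 (steps 1–9, then step 11); step 10 is a one-step side branch.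

**Steps most likely to fail**

1. Step 8 (proposed new method). The risks are opening of the activated oxirane at the inner carbon, a 1,2-shift before the C–C bond forms, fluoride capture at CH2, or loss of a proton from the cation in place of oxygen capture. The fallback makes the two bonds one after the other with known radical and hydrogen-atom-transfer chemistry. From 14, LiI/AcOH in THF opens the oxirane at CH2 to give (2R,4R)-1-iodo-3,3-dimethyl-4-(prop-1-en-2-yl)oct-7-yn-2-ol F1. A cobaloxime-catalysed, visible-light Heck-type cyclisation of the unactivated alkyl iodide (Co(dmgH)2(py)Cl, i-Pr2NEt, MeCN, blue LEDs) then closes the cyclohexane 6-endo and ends by loss of a hydrogen atom. This should give (1S,3R)-3-(but-3-yn-1-yl)-2,2-dimethyl-4-methylidenecyclohexan-1-ol F2 together with its endocyclic isomer (1S,5R)-5-(but-3-yn-1-yl)-4,6,6-trimethylcyclohex-3-en-1-ol F3. Both converge on 16 by Markovnikov intramolecular hydroalkoxylation under cobalt–salen hydrogen-atom-transfer conditions (Co(salen) catalyst, N-fluoro-2,4,6-trimethylpyridinium triflate, 1,1,3,3-tetramethyldisiloxane, PhCF3, rt), where the bridge can again form only on the face of the C4 oxygen.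

2. Step 6. The risks are sluggish addition of the short-lived carbenoid to the neopentylic ester, or collapse of the tetrahedral adduct followed by a second addition. The fallback makes the acyl carbon the electrophile toward a diazoalkane instead. From 10, nucleophilic demethylation (LiI, pyridine, reflux) gives (3R)-2,2-dimethyl-3-(prop-1-en-2-yl)hept-6-ynoic acid F4. Oxalyl chloride with catalytic DMF in CH2Cl2 gives (3R)-2,2-dimethyl-3-(prop-1-en-2-yl)hept-6-ynoyl chloride F5. Diazomethane (2 equiv, Et2O, 0 °C) gives (4R)-1-diazo-3,3-dimethyl-4-(prop-1-en-2-yl)oct-7-yn-2-one F6, and dry HCl in Et2O at 0 °C returns 12.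

3. Step 11. The risk is diversion of the ambident coumarin anion to alkylation at C3 or at the lactone oxygen (2-alkoxychromone), favoured by the peri methyl group that crowds O4. The fallback reverses the roles so that the ether oxygen comes from 19. POCl3 at reflux converts 22 into 4-chloro-5-methyl-2H-chromen-2-one F7, and the sodium alkoxide of 19 (NaH, THF, 0 °C) displaces chloride by addition–elimination at C4 to give 23.

**Further compounds**

F1 | step 8 | (2R,4R)-1-iodo-3,3-dimethyl-4-(prop-1-en-2-yl)oct-7-yn-2-ol | C#CCC[C@H](C(C)=C)C(C)(C)[C@@H](O)CI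
F2 | step 8 | (1S,3R)-3-(but-3-yn-1-yl)-2,2-dimethyl-4-methylidenecyclohexan-1-ol | C#CCC[C@H]1C(C)(C)[C@@H](O)CCC1=C
F3 | step 8 | (1S,5R)-5-(but-3-yn-1-yl)-4,6,6-trimethylcyclohex-3-en-1-ol | C#CCC[C@H]1C(C)(C)[C@@H](O)CC=C1C
F4 | step 6 | (3R)-2,2-dimethyl-3-(prop-1-en-2-yl)hept-6-ynoic acid | C#CCC[C@H](C(C)=C)C(C)(C)C(=O)O
F5 | step 6 | (3R)-2,2-dimethyl-3-(prop-1-en-2-yl)hept-6-ynoyl chloride | C#CCC[C@H](C(C)=C)C(C)(C)C(=O)Cl
F6 | step 6 | (4R)-1-diazo-3,3-dimethyl-4-(prop-1-en-2-yl)oct-7-yn-2-one | C#CCC[C@H](C(C)=C)C(C)(C)C(=O)C=[N+]=[N-]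
F7 | step 11 | 4-chloro-5-methyl-2H-chromen-2-one | Cc1cccc2oc(=O)cc(Cl)c12
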